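**Plan**

1. Retrosynthesis (eudesmane numbering): the angelate is cut at O3, ring B is simplified from the 6-en-8-one to a C8=C9 alkene, and ring A is traced back through the 3β-ol and the 3-keto-4α-ol to a 4-methyl-4-en-3-one. That ring is cut at C2–C3 and C4–C5 into propanal and a 2-methyl-2-vinylcyclohex-3-enone.
2. Enabling feature: in ring A the oxygenated C3 lies between the C2 methylene and C4, which carries methyl C15, so C3–C4–C15 is a propanal unit (C3 acyl carbon, C4 α-carbon). C2 is the end of a two-carbon arm on quaternary C10, and C5 is the carbonyl carbon next to C10 in ring B, whose C10 methyl and C7 three-carbon branch are those of carvone.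
3. Forward: (R)-carvone is hydrated (C11–OH) and vinylated at C10 through its extended dienolate, which completes ring B with a C8=C9 alkene. Ring A is then closed in one operation by hydroacylation of the vinyl group (C2–C3) and aldol cyclodehydration (C4=C5).
4. Ring A is finished by reductive enolate hydroxylation, ketone reduction and angeloylation; ring B by hydration of C8=C9 and oxidation–dehydrogenation to the 6-en-8-one.
5. Stereochemistry: C10 from dienolate attack anti to the C7 substituent of (R)-carvone (C7 is a removable control element that ends sp2); C5 and C4 from axial protonation and hydroxylation anti to the C10 methyl; C3 from axial hydride delivery.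

Key step: step 3

Remark: eudesmane numbering is used throughout (C14 = methyl on C10, C15 = methyl on C4, C11 = carbinol carbon on C7) and β is the face of C14; (R)-carvone, phenyl vinyl sulfoxide, propanal and angelic anhydride are taken as purchased.

**Route**

Step 1
Reactants: 1 (R)-(−)-carvone
Product: 2 (5R)-5-(2-hydroxypropan-2-yl)-2-methylcyclohex-2-en-1-one
Conditions: 50% aq. H2SO4, 0 °C to rt
Reagents that add atoms: water, O
Why: Acid-catalysed alkene hydration, in which the 1,1-disubstituted isopropenyl group is protonated to the tertiary cation and captured by water while the electron-poor enone alkene stays inert and the C7 stereocentre is not touched.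

Step 2
Reactants: 2 (5R)-5-(2-hydroxypropan-2-yl)-2-methylcyclohex-2-en-1-one; 3 phenyl vinyl sulfoxide
Product: 5 (2R,5S)-2-ethenyl-5-(2-hydroxypropan-2-yl)-2-methylcyclohex-3-en-1-one, via sulfoxide adduct 4 (not isolated)
Conditions: KOtBu (0.3 equiv), t-BuOH/THF, 0 °C to rt; aq. NH4Cl; crude 4, toluene, 110 °C
Reagents that add atoms: none
Why: Equilibrating deprotonation at C8 gives the extended dienolate, which should add through its α-carbon C10 to the vinyl sulfoxide (deconjugative Michael addition, as in α-alkylations of carvone dienolates), mainly on the face anti to the C7 hydroxyisopropyl group, which sets C10; thermal syn-elimination of benzenesulfenic acid from the crude adduct then unveils the vinyl group, and the minor C10 epimer is removed by chromatography at this stage.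

Step 3
Reactants: 5 (2R,5S)-2-ethenyl-5-(2-hydroxypropan-2-yl)-2-methylcyclohex-3-en-1-one; 6 propanal
Product: 8 (4aR,7S)-7-(2-hydroxypropan-2-yl)-1,4a-dimethyl-4,4a,7,8-tetrahydronaphthalen-2(3H)-one, via 1,5-diketone 7 (not isolated)
Conditions: RhCl(PPh3)3 (5 mol%), 2-amino-3-picoline (0.3 equiv), PhCO2H (0.1 equiv), propanal (3 equiv), toluene, 130 °C, sealed tube; then KOH (0.5 equiv), MeOH, 60 °C, same flask
Reagents that add atoms: none
Why: Propanal condenses with 2-amino-3-picoline to an aldimine whose pyridine nitrogen steers monovalent rhodium into the formyl C–H bond, the hydride adds to the internal carbon C1 of the vinyl group so that rhodium sits on the terminal C2, and reductive elimination forms C2–C3; hydrolysis of the ketimine releases ethyl ketone 7 (closest known reaction type: chelation-assisted intermolecular hydroacylation of 1-alkenes with aldehydes). KOH then enolises 7 at C4, and a 6-(enolexo)-exo-trig aldol addition to the C5 carbonyl followed by E1cB loss of water closes ring A as the tetrasubstituted C4=C5 enone, as in the second stage of a Robinson annulation. No stereocentre is created, and C10 (quaternary) and C7 (not acidic) cannot epimerise. The step needs chemoselectivity for the vinyl group over the C8=C9 alkene, which the substrate secures because only the vinyl group is monosubstituted and terminal; linear regiochemistry, secured by the neopentyl position of C1; and the right aldol pairing, secured because the competing C6-to-C3 aldol leads to a bridged ketol that cannot dehydrate and reverts.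

Step 4
Reactants: 8 (4aR,7S)-7-(2-hydroxypropan-2-yl)-1,4a-dimethyl-4,4a,7,8-tetrahydronaphthalen-2(3H)-one
Product: 10 (1S,4aR,7S,8aR)-1-hydroxy-7-(2-hydroxypropan-2-yl)-1,4a-dimethyl-3,4,4a,7,8,8a-hexahydronaphthalen-2(1H)-one, via dilithium enolate 9 (not isolated)
Conditions: Li (2.1 equiv), NH3(l)/THF, −78 °C; NH3 evaporated; 2-(phenylsulfonyl)-3-phenyloxaziridine (1.3 equiv), THF, −78 °C; aq. NH4Cl
Reagents that add atoms: 2-(phenylsulfonyl)-3-phenyloxaziridine, O=S(=O)(c1ccccc1)N1OC1c1ccccc1
Why: Dissolving-metal reduction of the enone (Birch-type conditions, the C11 hydroxyl serving as the single proton donor) should protonate C5 axially and give the trans-fused C3/C4 enolate regiospecifically, and electrophilic hydroxylation of that enolate by the oxaziridine should occur anti to the axial C10 methyl, which sets 5α-H and 4α-OH (4β-methyl), while the isolated C8=C9 alkene is not reduced.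

Step 5
Reactants: 10 (1S,4aR,7S,8aR)-1-hydroxy-7-(2-hydroxypropan-2-yl)-1,4a-dimethyl-3,4,4a,7,8,8a-hexahydronaphthalen-2(1H)-one
Product: 11 (1S,2S,4aR,7S,8aR)-7-(2-hydroxypropan-2-yl)-1,4a-dimethyl-1,2,3,4,4a,7,8,8a-octahydronaphthalene-1,2-diol
Conditions: NaBH4, MeOH, −20 °C
Reagents that add atoms: none
Why: Borohydride reduction of the C3 ketone, in which hydride should enter along the axial trajectory on the α-face, away from the axial 4β-methyl, to give the equatorial 3β-alcohol trans to the 4α-hydroxyl.

Step 6
Reactants: 11 (1S,2S,4aR,7S,8aR)-7-(2-hydroxypropan-2-yl)-1,4a-dimethyl-1,2,3,4,4a,7,8,8a-octahydronaphthalene-1,2-diol; 12 angelic anhydride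
Product: 13 (1S,2S,4aR,7S,8aR)-1-hydroxy-7-(2-hydroxypropan-2-yl)-1,4a-dimethyl-1,2,3,4,4a,7,8,8a-octahydronaphthalen-2-yl (2Z)-2-methylbut-2-enoate
Conditions: LiN(SiMe3)2 (1.05 equiv), THF, −78 °C; 12, −78 to 0 °C; aq. NH4Cl
Reagents that add atoms: none
Why: Alkoxide acylation, in which the lithium alkoxide of the only secondary hydroxyl (C3) is acylated by the symmetrical anhydride without a nucleophilic catalyst, so the (Z)-2-methylbut-2-enoyl group should not isomerise and the two hindered tertiary hydroxyls should stay free.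

Step 7
Reactants: 13 (1S,2S,4aR,7S,8aR)-1-hydroxy-7-(2-hydroxypropan-2-yl)-1,4a-dimethyl-1,2,3,4,4a,7,8,8a-octahydronaphthalen-2-yl (2Z)-2-methylbut-2-enoate
Product: 15 (1S,2S,4aR,6R,7S,8aR)-1,6-dihydroxy-7-(2-hydroxypropan-2-yl)-1,4a-dimethyldecahydronaphthalen-2-yl (2Z)-2-methylbut-2-enoate, via organomercurial 14 (not isolated)
Conditions: Hg(OAc)2 (1.2 equiv), THF/H2O (1:1), rt; then NaBH4, 3 M aq. NaOH, 0 °C
Reagents that add atoms: water, O
Why: Oxymercuration–demercuration, in which divalent mercury should add to the less hindered α-face of the C8=C9 alkene and water should open the mercurinium ion trans-diaxially at C8, so the hydroxyl ends on C8 (its configuration is irrelevant because C8 becomes a carbonyl) while the electron-poor angelate alkene does not react.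

Step 8
Reactants: 15 (1S,2S,4aR,6R,7S,8aR)-1,6-dihydroxy-7-(2-hydroxypropan-2-yl)-1,4a-dimethyldecahydronaphthalen-2-yl (2Z)-2-methylbut-2-enoate
Product: 17 (1S,2S,4aR,8aR)-1-hydroxy-7-(2-hydroxypropan-2-yl)-1,4a-dimethyl-6-oxo-1,2,3,4,4a,5,6,8a-octahydronaphthalen-2-yl (2Z)-2-methylbut-2-enoate, via 8-ketone 16 (not isolated)
Conditions: IBX (3.5 equiv), 4-methoxypyridine N-oxide (3.5 equiv), DMSO, rt to 55 °C
Reagents that add atoms: none
Why: IBX oxidation of the secondary C8 alcohol to the ketone followed by IBX-mediated dehydrogenation of that ketone, which can only occur towards C6–C7 because C9 is bonded to the quaternary C10, should give the 6-en-8-one and erase the C7 stereocentre.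

**Compound list**

1 | (R)-(−)-carvone, (5R)-2-methyl-5-(prop-1-en-2-yl)cyclohex-2-en-1-one | CC1=CC[C@@H](C(C)=C)CC1=O | starting material
2 | (5R)-5-(2-hydroxypropan-2-yl)-2-methylcyclohex-2-en-1-one | CC1=CC[C@@H](C(C)(C)O)CC1=O | intermediate
3 | phenyl vinyl sulfoxide, (ethenylsulfinyl)benzene, racemic | C=CS(=O)c1ccccc1 | starting material
4 | (2R,5S)-5-(2-hydroxypropan-2-yl)-2-methyl-2-[2-(phenylsulfinyl)ethyl]cyclohex-3-en-1-one, both configurations at sulfur | O=C1C[C@H](C(C)(C)O)C=C[C@@]1(C)CCS(=O)c1ccccc1 | intermediate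
5 | (2R,5S)-2-ethenyl-5-(2-hydroxypropan-2-yl)-2-methylcyclohex-3-en-1-one | O=C1C[C@H](C(C)(C)O)C=C[C@@]1(C)C=C | intermediate
6 | propanal | CCC=O | starting material
7 | (2R,5S)-5-(2-hydroxypropan-2-yl)-2-methyl-2-(3-oxopentyl)cyclohex-3-en-1-one | O=C1C[C@H](C(C)(C)O)C=C[C@@]1(C)CCC(=O)CC | intermediate
8 | (4aR,7S)-7-(2-hydroxypropan-2-yl)-1,4a-dimethyl-4,4a,7,8-tetrahydronaphthalen-2(3H)-one (11-hydroxy-7αH-eudesma-4,8-dien-3-one) | O=C1CC[C@]2(C)C=C[C@@H](C(C)(C)O)CC2=C1C | intermediate
9 | dilithium salt of the trans-fused (5α-H) reduction product of 8: lithium C3/C4 enolate and lithium C11 alkoxide | [Li+].[Li+].[O-]C1=C(C)[C@@H]2C[C@H](C(C)(C)[O-])C=C[C@@]2(C)CC1 | intermediate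
10 | (1S,4aR,7S,8aR)-1-hydroxy-7-(2-hydroxypropan-2-yl)-1,4a-dimethyl-3,4,4a,7,8,8a-hexahydronaphthalen-2(1H)-one (4α,11-dihydroxy-5α,7αH-eudesm-8-en-3-one) | O=C1CC[C@]2(C)C=C[C@@H](C(C)(C)O)C[C@H]2[C@]1(C)O | intermediate
11 | (1S,2S,4aR,7S,8aR)-7-(2-hydroxypropan-2-yl)-1,4a-dimethyl-1,2,3,4,4a,7,8,8a-octahydronaphthalene-1,2-diol (5α,7αH-eudesm-8-ene-3β,4α,11-triol) | O[C@H]1CC[C@]2(C)C=C[C@@H](C(C)(C)O)C[C@H]2[C@]1(C)O | intermediate
12 | angelic anhydride, (2Z)-2-methylbut-2-enoic anhydride | C/C=C(/C)C(=O)OC(=O)/C(C)=C\C | starting material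
13 | (1S,2S,4aR,7S,8aR)-1-hydroxy-7-(2-hydroxypropan-2-yl)-1,4a-dimethyl-1,2,3,4,4a,7,8,8a-octahydronaphthalen-2-yl (2Z)-2-methylbut-2-enoate (3β-angeloyloxy-5α,7αH-eudesm-8-ene-4α,11-diol) | C/C=C(/C)C(=O)O[C@H]1CC[C@]2(C)C=C[C@@H](C(C)(C)O)C[C@H]2[C@]1(C)O | intermediate
14 | 3β-angeloyloxy-9α-(acetoxymercurio)-5α,7αH-eudesmane-4α,8β,11-triol (trans-diaxial adduct of 13) | C/C=C(/C)C(=O)O[C@H]1CC[C@]2(C)[C@H]([Hg]OC(C)=O)[C@@H](O)[C@@H](C(C)(C)O)C[C@H]2[C@]1(C)O | intermediate
15 | (1S,2S,4aR,6R,7S,8aR)-1,6-dihydroxy-7-(2-hydroxypropan-2-yl)-1,4a-dimethyldecahydronaphthalen-2-yl (2Z)-2-methylbut-2-enoate (3β-angeloyloxy-5α,7αH-eudesmane-4α,8β,11-triol) | C/C=C(/C)C(=O)O[C@H]1CC[C@]2(C)C[C@@H](O)[C@@H](C(C)(C)O)C[C@H]2[C@]1(C)O | intermediate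
16 | 3β-angeloyloxy-4α,11-dihydroxy-5α,7αH-eudesman-8-one | C/C=C(/C)C(=O)O[C@H]1CC[C@]2(C)CC(=O)[C@@H](C(C)(C)O)C[C@H]2[C@]1(C)O | intermediate
17 | (1S,2S,4aR,8aR)-1-hydroxy-7-(2-hydroxypropan-2-yl)-1,4a-dimethyl-6-oxo-1,2,3,4,4a,5,6,8a-octahydronaphthalen-2-yl (2Z)-2-methylbut-2-enoate (3β-angeloyloxy-4α,11-dihydroxy-5αH-eudesm-6-en-8-one) | C/C=C(/C)C(=O)O[C@H]1CC[C@]2(C)CC(=O)C(C(C)(C)O)=C[C@H]2[C@]1(C)O | target

Total step count: 8. Longest linear sequence: 8 steps (1 to 17).

**Steps most likely to fail**

Step 3. Propanal may self-condense under the amine/acid conditions at 130 °C, the rhodium hydride may migrate the C8=C9 double bond, or the hydroacylation may stall before ring A can close. The fallback sets out from 2 and builds the same diketone by a Robinson annulation instead: the extended dienolate of 2 (KOtBu, t-BuOH) adds through C10 to pent-1-en-3-one to give 7, now isolated, and KOH in MeOH closes ring A to 8, where the route is rejoined. This fallback makes no compound outside the list (F0).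

Step 2. Facial selectivity at C10 may be poor, the dienolate may react through C8 or oxygen, the kinetic cross-conjugated enolate may trigger a second Michael closure, or the sulfoxide elimination may be incomplete. The fallback sets out from 2 and replaces the Michael acceptor by an irreversible, bulkier electrophile: the potassium dienolate is ethynylated with 1-[(trimethylsilyl)ethynyl]-1,2-benziodoxol-3(1H)-one in the presence of fluoride to give (2S,5S)-2-ethynyl-5-(2-hydroxypropan-2-yl)-2-methylcyclohex-3-en-1-one F1, and semihydrogenation over Pd/CaCO3 poisoned with Pb(OAc)2 and quinoline returns to the route at 5.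

Step 7. Mercuration of the hindered disubstituted alkene may be slow, the regiocontrol of the opening may erode, or hydroxide and borohydride may attack the angelate during demercuration. The fallback sets out from 13 and separates C–O bond formation from the reduction: N-bromosuccinimide in aqueous acetone forms the bromonium ion on the α-face and water opens it trans-diaxially to 3β-angeloyloxy-9α-bromo-5α,7αH-eudesmane-4α,8β,11-triol F2, and radical debromination with Bu3SnH and AIBN in toluene at 80 °C returns to the route at 15.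

Further compounds
F0 | step 3 | none | none
F1 | step 2 | (2S,5S)-2-ethynyl-5-(2-hydroxypropan-2-yl)-2-methylcyclohex-3-en-1-one | O=C1C[C@H](C(C)(C)O)C=C[C@@]1(C)C#C
F2 | step 7 | 3β-angeloyloxy-9α-bromo-5α,7αH-eudesmane-4α,8β,11-triol | C/C=C(/C)C(=O)O[C@H]1CC[C@]2(C)[C@H](Br)[C@@H](O)[C@@H](C(C)(C)O)C[C@H]2[C@]1(C)O
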